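The route opens furan ring C at two bonds: furan O–aryl and coumarin C3–aryl. Both bonds end on adjacent carbons of phenol ring D (C10a and C6b, coumestan numbering), which is the ortho pattern an aryne accepts in one event. Fluoride-triggered union of 5-benzyloxy-3-chlorobenzyne with the O–C4=C3 unit of the ring A–B–E coumarin therefore forms both bonds, closes ring C and joins the two halves. The coumarin enters as the phenyliodonium ylide of the chroman-fused 4-hydroxy-7-methoxycoumarin. The aryne is released from an ortho-silylaryl triflate whose chlorine steers the addition and leaves with the benzyl group in the final hydrogenolysis.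

Key step: step 8

Remark on the chemistry: rings are lettered A (alkoxy-substituted benzo ring), B (lactone), C (furan), D (phenol ring) and E (2,2-dimethyldihydropyran); coumarin numbering is used for 6 and 7, coumestan numbering (C1–C4 ring A, C6 lactone carbonyl, C6a–C6b the bond from coumarin C3 to ring D, C7–C10 ring D, O11 furan oxygen) for 16–19; the target has no stereocentre, so no stereocontrol is needed.

Step 1
Reactants: 1 2',6'-dihydroxy-4'-methoxyacetophenone; 2 isoprene
Product: 4 1-(7-hydroxy-5-methoxy-2,2-dimethylchroman-8-yl)ethanone, via C-prenyl phenol 3 (not isolated)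
Conditions: Amberlyst 15, THF–heptane, 65–70 °C, 2 (1.0 equiv) added slowly
Reagents that add atoms: none
Why: Friedel–Crafts prenylation of the phloroglucinol-type ring (C3' and C5' are equivalent, so only one mono-adduct 3 exists) followed by acid-catalysed Markovnikov hydroalkoxylation of the prenyl alkene by the 2'-OH, the only phenol next to it, is a known one-pot chroman synthesis from hydroxyacetophenones and isoprene, and keeping isoprene at one equivalent holds back a second annulation.

Step 2
Reactants: 4 1-(7-hydroxy-5-methoxy-2,2-dimethylchroman-8-yl)ethanone; 5 diethyl carbonate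
Product: 6 10-hydroxy-5-methoxy-2,2-dimethyl-3,4-dihydro-2H,8H-pyrano[2,3-f]chromen-8-one (the ring A–B–E 4-hydroxycoumarin)
Conditions: NaH (4 equiv), 5 (excess), toluene, 110 °C; then 1 M HCl
Reagents that add atoms: none
Why: Claisen-type acylation of the methyl ketone enolate by diethyl carbonate and lactonisation with the neighbouring phenoxide is the standard route from ortho-hydroxyacetophenones to 4-hydroxycoumarins, the product rests as its stable sodium enolate until the acid quench, and both ethers and ring E are inert to NaH.

Step 3
Reactants: 6 the ring A–B–E 4-hydroxycoumarin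
Product: 7 phenyliodonium ylide of 6 (3-phenyliodonio 4-olate zwitterion)
Conditions: PhI(OAc)2 (1.05 equiv), Na2CO3 (2 equiv), H2O–MeOH, 0 °C to rt, solid filtered off
Reagents that add atoms: (diacetoxyiodo)benzene, CC(=O)OI(OC(C)=O)c1ccccc1
Why: Condensation of an acidic cyclic 1,3-dicarbonyl compound with PhI(OAc)2 under mild base (ligand exchange at trivalent iodine) is the usual preparation of stabilised iodonium ylides and is established for 4-hydroxycoumarins, ring A has no free phenol to be oxidised, and the zwitterion should separate from the aqueous medium.

Step 4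
Reactants: 8 4-(benzyloxy)phenol
Product: 9 4-(benzyloxy)-2-chlorophenol
Conditions: SO2Cl2 (1.0 equiv), CH2Cl2, 0 °C to rt
Reagents that add atoms: sulfuryl chloride, O=S(=O)(Cl)Cl
Why: Electrophilic aromatic chlorination goes ortho to the free OH, the stronger donor whose para position is blocked, as in the known monochlorination of 4-alkoxyphenols, and one equivalent at low temperature avoids dichlorination and leaves the benzyl ether intact.

Step 5
Reactants: 9 4-(benzyloxy)-2-chlorophenol
Product: 10 4-(benzyloxy)-2-bromo-6-chlorophenol
Conditions: NBS (1.05 equiv), i-Pr2NH (10 mol%), CH2Cl2, 0 °C to rt, dark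
Reagents that add atoms: N-bromosuccinimide, O=C1CCC(=O)N1Br
Why: Amine-catalysed electrophilic ortho-bromination of phenols with NBS takes the one remaining position ortho to OH, and ionic conditions in the dark spare the benzylic CH2.

Step 6
Reactants: 10 4-(benzyloxy)-2-bromo-6-chlorophenol
Product: 11 [4-(benzyloxy)-2-bromo-6-chlorophenoxy]trimethylsilane
Conditions: HMDS (neat or THF), 75 °C; evaporate
Reagents that add atoms: hexamethyldisilazane, C[Si](C)(C)N[Si](C)(C)C
Why: O-silylation of a phenol with HMDS needs no added base and no aqueous work-up, so the hydrolytically labile aryl silyl ether is obtained simply by evaporation and touches no other group.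

Step 7
Reactants: 11 [4-(benzyloxy)-2-bromo-6-chlorophenoxy]trimethylsilane
Product: 14 4-(benzyloxy)-2-chloro-6-(trimethylsilyl)phenyl trifluoromethanesulfonate, via aryllithium 12 (not isolated), via lithium silylphenoxide 13 (not isolated)
Conditions: n-BuLi (1.1 equiv), THF, −78 °C; then Tf2O (1.2 equiv), −78 °C
Reagents that add atoms: triflic anhydride, O=S(=O)(OS(=O)(=O)C(F)(F)F)C(F)(F)F
Why: Bromine–lithium exchange outruns any reaction at C–Cl, at the benzylic CH2 or at silicon, aryllithium 12 undergoes the retro-Brook (1,3 O-to-C) silyl shift to phenoxide 13, and Tf2O traps the phenoxide, which is the standard sequence to ortho-silylaryl triflates including the parent 2-chloro-6-silyl case.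

Step 8
Reactants: 7 phenyliodonium ylide of the ring A–B–E 4-hydroxycoumarin; 14 4-(benzyloxy)-2-chloro-6-(trimethylsilyl)phenyl trifluoromethanesulfonate
Product: 17 9-(benzyloxy)-7-chloro-3-methoxycoumestan carrying ring E (O on C1; CH2 on C2), via chlorobenzyne 15 (not isolated), via cyclic iodane 16 (not isolated)
Conditions: CsF (3 equiv), 4 Å MS, MeCN, rt, 14 (1.5 equiv) added slowly
Reagents that add atoms: none
Why: CsF desilylates 14 and loss of triflate gives aryne 15; the C4 oxygen of ylide 7, which holds most of the negative charge, adds to the aryne carbon meta to chlorine, and the aryl anion formed beside the C–Cl bond is captured by the nearby cationic trivalent iodine to give the six-membered iodane 16. Ligand coupling at iodine then joins C3 to that aryl carbon and expels iodobenzene, so furan ring C closes as a formal [3+2] annulation (the three atoms O–C4=C3 plus the two aryne carbons) by contraction of the six-membered iodacycle to the five-membered ring. The closest known reaction is the metal-free, CsF-mediated benzofuran synthesis from ortho-silylaryl triflates and phenyliodonium ylides of cyclic 1,3-dicarbonyl compounds, of which the 4-oxycoumarin ylide is the lactone member. No stereocentre is formed. Two selectivities are needed: orientation on the aryne, secured by chlorine, whose inductive pull and distortion of the triple bond make the remote carbon the electrophilic one and override the weak, unreliable bias of the benzyloxy group, so that OBn ends para to the new C–C bond (C9); and reaction through O4 instead of the lactone carbonyl oxygen, secured by the higher charge density of the ketone-type enolate oxygen. Chlorine is preferred to bromine because it polarises the aryne more strongly, crowds the C6 carbonyl less from C7 and is expelled less readily from the ortho-haloaryl anion, while lactone, methyl ether, benzyl ether and ring E are inert to CsF in MeCN at room temperature.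

Step 9
Reactants: 17 9-(benzyloxy)-7-chloro-3-methoxycoumestan carrying ring E
Product: 19 target coumestan (9-hydroxy-3-methoxycoumestan carrying ring E), via chlorophenol 18 (not isolated)
Conditions: H2 (1 atm), 10% Pd/C, THF–MeOH, rt; then Et3N (3 equiv), H2 (1 atm), rt
Reagents that add atoms: none
Why: Heterogeneous hydrogenolysis is run in two stages in one flask, the aryl benzyl ether being cleaved first in amine-free medium (amines can slow O-debenzylation on Pd/C) and Et3N then being added to take up HCl and accelerate the known Pd/C hydrodechlorination of the aryl chloride, while the aromatic furan, the lactone, the methyl ether and ring E offer nothing reducible at one atmosphere.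

Compound list
1 | 2',6'-dihydroxy-4'-methoxyacetophenone | CC(=O)c1c(O)cc(OC)cc1O | starting material
2 | isoprene (2-methylbuta-1,3-diene) | C=CC(C)=C | starting material
3 | 1-[2,6-dihydroxy-4-methoxy-3-(3-methylbut-2-en-1-yl)phenyl]ethanone (not isolated) | CC(=O)c1c(O)cc(OC)c(CC=C(C)C)c1O | intermediate
4 | 1-(7-hydroxy-5-methoxy-2,2-dimethylchroman-8-yl)ethanone | CC(=O)c1c(O)cc(OC)c2c1OC(C)(C)CC2 | intermediate
5 | diethyl carbonate | CCOC(=O)OCC | starting material
6 | 10-hydroxy-5-methoxy-2,2-dimethyl-3,4-dihydro-2H,8H-pyrano[2,3-f]chromen-8-one (4-hydroxy-7-methoxycoumarin with ring E fused through O at C5 and CH2 at C6) | COc1cc2oc(=O)cc(O)c2c2c1CCC(C)(C)O2 | intermediate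
7 | phenyliodonium ylide of 6 (phenyliodonio group on C3, olate on C4) | COc1cc2oc(=O)c([I+]c3ccccc3)c([O-])c2c2c1CCC(C)(C)O2 | intermediate
8 | 4-(benzyloxy)phenol | Oc1ccc(OCc2ccccc2)cc1 | starting material
9 | 4-(benzyloxy)-2-chlorophenol | Oc1ccc(OCc2ccccc2)cc1Cl | intermediate
10 | 4-(benzyloxy)-2-bromo-6-chlorophenol | Oc1c(Br)cc(OCc2ccccc2)cc1Cl | intermediate
11 | [4-(benzyloxy)-2-bromo-6-chlorophenoxy]trimethylsilane | C[Si](C)(C)Oc1c(Br)cc(OCc2ccccc2)cc1Cl | intermediate
12 | [5-(benzyloxy)-3-chloro-2-(trimethylsilyloxy)phenyl]lithium (not isolated) | [Li]c1cc(OCc2ccccc2)cc(Cl)c1O[Si](C)(C)C | intermediate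
13 | lithium 4-(benzyloxy)-2-chloro-6-(trimethylsilyl)phenoxide (not isolated) | [Li+].[O-]c1c(Cl)cc(OCc2ccccc2)cc1[Si](C)(C)C | intermediate
14 | 4-(benzyloxy)-2-chloro-6-(trimethylsilyl)phenyl trifluoromethanesulfonate | C[Si](C)(C)c1cc(OCc2ccccc2)cc(Cl)c1OS(=O)(=O)C(F)(F)F | intermediate
15 | 5-(benzyloxy)-3-chlorobenzyne (1-benzyloxy-3-chloro-4,5-didehydrobenzene; not isolated) | ClC1=CC(OCc2ccccc2)=CC#C1 | intermediate
16 | six-membered cyclic iodane: iodine bears phenyl, coumarin C3 and the ring D carbon next to chlorine; O4 is bound to the neighbouring ring D carbon (not isolated) | COc1cc2oc(=O)c3c(Oc4cc(OCc5ccccc5)cc(Cl)c4I3c3ccccc3)c2c2c1CCC(C)(C)O2 | intermediate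
17 | 9-(benzyloxy)-7-chloro-3-methoxycoumestan with ring E fused through O at C1 and CH2 at C2 | COc1cc2oc(=O)c3c4c(Cl)cc(OCc5ccccc5)cc4oc3c2c2c1CCC(C)(C)O2 | intermediate
18 | 7-chloro-9-hydroxy-3-methoxycoumestan with ring E (not isolated) | COc1cc2oc(=O)c3c4c(Cl)cc(O)cc4oc3c2c2c1CCC(C)(C)O2 | intermediate
19 | CNP0304440.0: 9-hydroxy-3-methoxycoumestan with the 2,2-dimethyldihydropyran ring E fused through O at C1 and CH2 at C2 (achiral) | COc1cc2oc(=O)c3c4ccc(O)cc4oc3c2c2c1CCC(C)(C)O2 | target

Total step count: 9 (coumarin branch steps 1–3, aryne branch steps 4–7, union and finish steps 8–9).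
Longest linear sequence: 6 steps (8 → 9 → 10 → 11 → 14 → 17 → 19).

Steps most likely to fail

1. Step 8.
- **What may go wrong:** Four processes threaten the step: loss of orientation in the addition to the unsymmetrical aryne, competing attack through the lactone carbonyl oxygen, expulsion of chloride from the ortho-chloroaryl anion before iodine captures it, and phenyl migration within the ylide.
- **Fallback:** It builds the same two bonds stepwise by cross-coupling and cyclodehydration, and sets out from 7.
- A Suzuki–Miyaura-type coupling of the iodonium zwitterion with commercial 2,4-bis(benzyloxy)phenylboronic acid (Pd(P(t-Bu)3)2, LiOH, DME–H2O, rt) is a known reaction of coumarin iodonium ylides. It should give the 3-[2,4-bis(benzyloxy)phenyl]-4-hydroxycoumarin F1.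
- Hydrogenolysis (H2, 10% Pd/C, EtOAc–MeOH, rt) should give the 3-(2,4-dihydroxyphenyl)-4-hydroxycoumarin F2.
- The classical acid-catalysed cyclodehydration (p-TsOH, toluene, reflux), in which the 2'-OH replaces the C4 hydroxyl, closes ring C with unambiguous regiochemistry. The fallback comes back to the route at target 19.
- Benzyl protection is chosen over methyl so that the ring A methyl ether is never put at risk.

2. Step 1.
- **What may go wrong:** A second annulation may occur at the remaining nucleophilic ring position, and acid-induced oligomerisation of isoprene may leave poor conversion.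
- **Fallback:** It replaces cationic alkylation by a condensation–electrocyclisation, and sets out from 1.
- Condensation with 3-methylbut-2-enal (ethylenediammonium diacetate, toluene, reflux) proceeds through an ortho-quinone methide and oxa-6π ring closure. It should give the chromene alloevodionol F3, again as the only possible mono-adduct.
- Hydrogenation of its C3=C4 alkene (H2, 10% Pd/C, EtOAc, rt) comes back to the route at 4.

3. Step 9.
- **What may go wrong:** Hydrodechlorination may stall at the hindered, electron-rich C7–Cl bond, the heterogeneous catalyst may be poisoned, or the flat substrate may be poorly soluble.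
- **Fallback:** It separates the two reductions and moves the C–Cl cleavage to a homogeneous catalyst, and sets out from 17.
- Oxidative addition of zerovalent palladium bearing a bulky biarylphosphine, with formate as hydride source (Pd(OAc)2, XPhos, HCO2Na, DMF, 80 °C), should give the chlorine-free 9-(benzyloxy)-3-methoxycoumestan with ring E F4.
- Ordinary amine-free hydrogenolysis (H2, 10% Pd/C, THF–MeOH, rt) then comes back to the route at 19.

Further compounds
F1 | step 8 | 3-[2,4-bis(benzyloxy)phenyl] derivative of 4-hydroxycoumarin 6 | COc1cc2oc(=O)c(-c3ccc(OCc4ccccc4)cc3OCc3ccccc3)c(O)c2c2c1CCC(C)(C)O2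
F2 | step 8 | 3-(2,4-dihydroxyphenyl) derivative of 4-hydroxycoumarin 6 | COc1cc2oc(=O)c(-c3ccc(O)cc3O)c(O)c2c2c1CCC(C)(C)O2
F3 | step 1 | alloevodionol, 1-(7-hydroxy-5-methoxy-2,2-dimethyl-2H-chromen-8-yl)ethanone | CC(=O)c1c(O)cc(OC)c2c1OC(C)(C)C=C2
F4 | step 9 | 9-(benzyloxy)-3-methoxycoumestan with ring E fused through O at C1 and CH2 at C2 | COc1cc2oc(=O)c3c4ccc(OCc5ccccc5)cc4oc3c2c2c1CCC(C)(C)O2
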